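(The numbers in the tables are calculated on assumed constants; scatter was added.)

I take the over-reaction product to grow out of target, so I treat target as a tank with an inflow and a drain, and the drain fills the product.

| flask | substrate | coupling partner | remark | time |
|---|---|---|---|---|
| grey | 22 mM | 55 mM | the very flask that is asked about, followed so far |  |
| flask | 22 mM | 55.0 mM |  | 15 d |

grey run (percent of the substrate charged)

| time / d | over-reaction product / % | target / % |
|---|---|---|
| 0.625 | 2.7 | 0.6 |
| 1.67 | 8.5 | 1.8 |
| 3.00 | 17.8 | 1.5 |
| 5.00 | 28.7 | 1.1 |

(each reading ± 0.5 percentage points)

- ratio of over-reaction product to target at 5.0 h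
- ratio of over-reaction product to target at 40 h
- ratio of over-reaction product to target at 15 d

Start from the balance of the limiting reagent, substrate (22 mM against 55.0 mM of coupling partner). The charge is c_target, plus c_over-reaction product, plus an unseen stock, which in the grey run at 5.00 d is still 70.2 %. Between 3.00 d and 5.00 d the product climbs with slope 0.0545 d⁻¹, in fractions of the charge. That gives

d c_over-reaction product/dt = c_target/τ, with τ = mean c_target/slope = 0.239 d

This τ, target's time constant of loss to over-reaction product, is a pseudo-first-order reading, and each target reading in it scatters by 0.5 percentage points.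

First instants: 5.0 h is shorter than τ, so the tank is still filling and, for a steady inflow,

ratio ≈ 0.5 · t/τ = 0.437

Middle: 40 h is much longer than τ, so target sits in a steady state. The slope of the grey run across 0.625 d to 3.00 d then gives

ratio = c_over-reaction product/(τ · slope) = 5.60

End: I let the slope follow the stock at 0.0722 d⁻¹, so the stock falls to 34.1 %. With τ held fixed,

ratio = 112

The forecast, which parts from my figures at the early and late times, gives 4, 5 and 240, reading that “much of the product seems to form directly, in parallel”. The flask gives 0.427, 5.62 and 85.2.

    substrate ⇌ intermediate A (K = 18.0, k = 3.20 × 10⁻⁵ s⁻¹)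
    coupling partner + intermediate A ⇌ intermediate B (K = 32.0 M⁻¹, k = 0.00140 M⁻¹ s⁻¹)
    intermediate A ⇌ intermediate C (K = 2.40, k = 7.60 × 10⁻⁵ s⁻¹)
    intermediate A → target (k = 4.20 × 10⁻⁶ s⁻¹)
    coupling partner + target → over-reaction product (k = 0.00100 M⁻¹ s⁻¹)

In this flask substrate passes first into the intermediates: at 1.50 d it stands at 2.57 %, with intermediates A, B and C at 17.9 %, 27.5 % and 42.7 % and target at 1.59 %. Intermediate A then goes on feeding target, which at 15.0 d is made at 0.981 of the rate it is used, while the product reaches 65.9 %. The half-life from my τ, read between 3.00 d and 5.00 d, is 0.166 d, which stands beside the 0.16 d of the over-reaction step at 0.252 d. The late ratio lies below my figure, with coupling partner down to 70.1 %.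

In the neighbour flask with 14 mM of coupling partner, τ scaled inversely with that charge becomes 0.937 d, so with the inflow taken as unchanged the early ratio should be 0.111. The computed value is 0.0962.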